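**Retrosynthetic overview**
1. The C7–CH2–pyranone bridge is cut by a Mannich/Michael methylenation between the pyranone and the only free arene carbon (CH2 from an iminium salt).
2. The pyranone is cut to an open-chain 3,5-dioxo ester (β-keto ester dianion + Weinreb amide) and is closed by lactonisation in the final flask.
3. The dihydrofuran (C3–C3a and O1–C2) is cut by a dehydrative (3+2) annulation of the acylphloroglucinol C–H/O–H pair with isoprene monoxide under zerovalent palladium and a chiral diphosphine; this sets C2.
4. The aryl ketone is cut by Friedel–Crafts acylation of phloroglucinol with chiral-pool (R)-2-methylbutanoyl chloride, which brings in the side-chain stereocentre.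
5. Ring order: the benzene ring is bought; the dihydrofuran closes first and the pyranone second, both in the one-flask final operation.

Assumption: (2R)-2-methylbutanoic acid of ≥98% ee is bought as such, and the (R,R) ligand is taken to give the (2R) ether by analogy with related phenol cyclisations (its (S,S) mirror image is the drop-in replacement if the first run shows the opposite sense).

**Step 1**
Reactants: 1 benzene-1,3,5-triol (phloroglucinol); 2 (2R)-2-methylbutanoic acid
Product: 4 (2R)-2-methyl-1-(2,4,6-trihydroxyphenyl)butan-1-one, via acid chloride 3 (not isolated)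
Conditions: 2, (COCl)2 (1.05 equiv), DMF (cat.), CH2Cl2, 0 to 25 °C, volatiles removed cold; then 1 (1.2 equiv), AlCl3 (3.5 equiv), PhNO2/CH2Cl2, 0 to 35 °C; aq. HCl work-up
Reagents that add atoms: oxalyl chloride, O=C(Cl)C(Cl)=O (its chlorine is in 3 only, none of its atoms is in 4)
Why: Friedel–Crafts C-acylation of the very electron-rich triol (any O-acyl material drains to the chelated C-acyl ketone by Fries migration under excess AlCl3), run without base and at low temperature so that the α-stereocentre carried in from 2 is not enolised.

**Step 2**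
Reactants: 5 methyl 3-oxopentanoate; 6 N-methoxy-N-methylpropanamide
Product: 7 methyl 4-methyl-3,5-dioxoheptanoate
Conditions: NaH (1.1 equiv), THF, 0 °C; n-BuLi (1.05 equiv), 0 °C; then 6 (1.0 equiv), −78 to 0 °C; aq. HCl
Reagents that add atoms: N-methoxy-N-methylpropanamide (6), CCC(=O)N(C)OC
Why: Huckin–Weiler dianion γ-acylation (Claisen type): only the γ-carbanion (C4) of the 1,3-dianion reacts and the chelated tetrahedral adduct of the Weinreb amide stops at mono-acylation; C4 of 7 is a racemic, enolisable centre that becomes sp2 in the pyranone.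

**Step 3**
Reactants: 4; 7; 8 2-methyl-2-vinyloxirane (isoprene monoxide, racemic); 9 N,N-dimethylmethyleneiminium iodide
Product: 15 3-{[(2R)-4,6-dihydroxy-5-[(2R)-2-methylbutanoyl]-2-(prop-1-en-2-yl)-2,3-dihydro-1-benzofuran-7-yl]methyl}-6-ethyl-4-hydroxy-5-methyl-2H-pyran-2-one, via allylic alcohol 10 (not isolated), via dihydrobenzofuran 11 (not isolated), via pyranone 12 (not isolated), via Mannich base 13 (not isolated), via pyranone methide 14 (not isolated)
Conditions: 4 (1.0 equiv), 8 (0.95 equiv), Pd2(dba)3·CHCl3 (2.5 mol%), (R,R)-DACH-phenyl Trost ligand [N,N′-(1R,2R)-cyclohexane-1,2-diylbis(2-diphenylphosphanylbenzamide)] (7.5 mol%), BEt3 (30 mol%), THF, 25 to 40 °C; then thiol-functionalised silica, 7 (1.0 equiv), DBU (2.5 equiv), 60 °C; then AcOH (3 equiv), 9 (1.05 equiv), MeCN, 40 °C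
Reagents that add atoms: 2-methyl-2-vinyloxirane (8), C=CC1(C)CO1; methyl 4-methyl-3,5-dioxoheptanoate (7), CCC(=O)C(C)C(=O)CC(=O)OC; N,N-dimethylmethyleneiminium iodide (9), C=[N+](C)C.[I-]
Why: Proposed new method: zerovalent palladium opens 8 to a zwitterionic π-allyl whose alkoxide deprotonates 4, and ring carbon C3 of the phenoxide adds at the unsubstituted allyl terminus to give 10 (Tsuji–Trost 1,4-addition of a soft carbon nucleophile to a vinyl epoxide; O-allyl ethers formed reversibly re-ionise and drain to the C–C product); BEt3 then re-ionises the allylic alcohol (as in palladium/trialkylborane C-allylation of benzene polyols with free allyl alcohols) and the most acidic, non-chelated para-OH closes 5-exo on the internal allyl carbon inside the chiral pocket of the ligand, fast π–σ–π equilibration making the alkene geometry of 10 irrelevant and catalyst control setting C2 as R in 11 (closest known reaction: Trost asymmetric allylic etherification of phenol-tethered allyl carbonates to 2-vinylchromans and 2-isopropenyl-2,3-dihydrobenzofurans); in the same flask, with palladium sequestered and 11 parked as an unreactive phenoxide, DBU lactonises 7 to 12 (standard 3,5-dioxo ester to 4-hydroxy-2-pyranone cyclisation), and the Mannich base 13 of 12 loses dimethylamine to methide 14, which is trapped by C7, the only free aromatic carbon of 11 (Mannich/Michael methylene bridging), so that the dihydrofuran and the pyranone are both closed in this single operation.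

**Compound list**
1 | benzene-1,3,5-triol (phloroglucinol) | Oc1cc(O)cc(O)c1 | starting material
2 | (2R)-2-methylbutanoic acid | CC[C@@H](C)C(=O)O | starting material
3 | (2R)-2-methylbutanoyl chloride | CC[C@@H](C)C(Cl)=O | intermediate
4 | (2R)-2-methyl-1-(2,4,6-trihydroxyphenyl)butan-1-one | CC[C@@H](C)C(=O)c1c(O)cc(O)cc1O | intermediate
5 | methyl 3-oxopentanoate | CCC(=O)CC(=O)OC | starting material
6 | N-methoxy-N-methylpropanamide | CCC(=O)N(C)OC | starting material
7 | methyl 4-methyl-3,5-dioxoheptanoate (racemic at C4, keto–enol mixture) | CCC(=O)C(C)C(=O)CC(=O)OC | intermediate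
8 | 2-methyl-2-vinyloxirane (isoprene monoxide, racemic) | C=CC1(C)CO1 | starting material
9 | N,N-dimethylmethyleneiminium iodide | C=[N+](C)C.[I-] | starting material
10 | (2R)-1-{2,4,6-trihydroxy-3-[(2E)-4-hydroxy-3-methylbut-2-en-1-yl]phenyl}-2-methylbutan-1-one | CC[C@@H](C)C(=O)c1c(O)cc(O)c(C/C=C(\C)CO)c1O | intermediate
11 | (2R)-1-[(2R)-4,6-dihydroxy-2-(prop-1-en-2-yl)-2,3-dihydro-1-benzofuran-5-yl]-2-methylbutan-1-one | C=C(C)[C@H]1Cc2c(O)c(C(=O)[C@H](C)CC)c(O)cc2O1 | intermediate
12 | 6-ethyl-4-hydroxy-5-methyl-2H-pyran-2-one | CCc1oc(=O)cc(O)c1C | intermediate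
13 | 3-[(dimethylamino)methyl]-6-ethyl-4-hydroxy-5-methyl-2H-pyran-2-one | CCc1oc(=O)c(CN(C)C)c(O)c1C | intermediate
14 | 6-ethyl-5-methyl-3-methylidene-2H-pyran-2,4(3H)-dione | C=C1C(=O)OC(CC)=C(C)C1=O | intermediate
15 | 3-{[(2R)-4,6-dihydroxy-5-[(2R)-2-methylbutanoyl]-2-(prop-1-en-2-yl)-2,3-dihydro-1-benzofuran-7-yl]methyl}-6-ethyl-4-hydroxy-5-methyl-2H-pyran-2-one | C=C(C)[C@H]1Cc2c(O)c(C(=O)[C@H](C)CC)c(O)c(Cc3c(O)c(C)c(CC)oc3=O)c2O1 | target

**Totals**
Total step count: 3. Longest linear sequence: 2 (step 1 then step 3, or step 2 then step 3).

**Steps most likely to fail, with fallbacks**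

Step 3 is the weakest step. The risks are:
- O-attack or branched attack on the vinyl-epoxide allyl instead of linear C-attack;
- sluggish ionisation of the allylic alcohol 10;
- closure through the chelated ortho-OH, giving the angular 7-acyl isomer;
- mono- versus bis-annulation of 4;
- imperfect ee (the (2S) epimer is a diastereomer of 15 and can be removed by chromatography);
- catalyst carry-over into the basic and Mannich stages.

The fallback sets out from 4 and comes back at 11. Mono-iodination of 4 with N-iodosuccinimide (MeCN, 0 °C) gives (2R)-1-(2,4,6-trihydroxy-3-iodophenyl)-2-methylbutan-1-one F3. A Larock-type enantioselective Heck/Tsuji–Trost heteroannulation of F3 with isoprene (Pd(OAc)2, chiral phosphoramidite ligand, K2CO3, 1,4-dioxane, 80 °C) follows: the aryl–palladium species adds to the unsubstituted vinyl end of the diene and the para-phenoxide captures the π-allyl at its internal carbon. This gives 11, which is isolated, purified and checked for ee and regiochemistry. The DBU/7 and 9 stages are then run on it as separate, palladium-free operations.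

Step 1 is second. The risks are partial racemisation of the α-centre under AlCl3 and over-acylation. The fallback sets out from 3 and comes back at 4. 1,3,5-Trimethoxybenzene is acylated in place of 1 (SnCl4, CH2Cl2, −20 °C; no free phenol, no aluminium chelate, low temperature) to (2R)-2-methyl-1-(2,4,6-trimethoxyphenyl)butan-1-one F1. The three methyl ethers are then cleaved with BBr3 (CH2Cl2, −78 to 25 °C) to give 4; ee is checked by chiral HPLC.

Step 2 is third. The risks are incomplete dianion formation, O-acylation and self-condensation of 5. The fallback sets out from 5 and comes back at 7. Aldol addition of the same dianion to propanal gives methyl 5-hydroxy-4-methyl-3-oxoheptanoate F2 (mixture of diastereomers), which Dess–Martin periodinane (CH2Cl2, 25 °C) oxidises to 7.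

**Further compounds**
F1 | step 1 | (2R)-2-methyl-1-(2,4,6-trimethoxyphenyl)butan-1-one | CC[C@@H](C)C(=O)c1c(OC)cc(OC)cc1OC
F2 | step 2 | methyl 5-hydroxy-4-methyl-3-oxoheptanoate (mixture of diastereomers) | CCC(O)C(C)C(=O)CC(=O)OC
F3 | step 3 | (2R)-1-(2,4,6-trihydroxy-3-iodophenyl)-2-methylbutan-1-one | CC[C@@H](C)C(=O)c1c(O)cc(O)c(I)c1O
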